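Ring B of the naphthoquinone (C1=O flanked by C2–OMe and C8a; aryl ring C on C8) is cut into three two-carbon alkyne units, C4a–C5, C6–C7 and C8–C8a. The first and third are already tied together by the C4–C3–C2–C1 chain of ring A, so one ruthenium-catalysed [2+2+2] cyclotrimerisation forms C4a–C8a, C5–C6 and C7–C8 and closes rings A and B at once. The precursor is an acyclic 1,7-diyne-3,6-dione with a free alkyne terminus (future C5), the dimethoxyphenyl group on future C8 and the methoxy group on C2; its partner is methoxyethyne. The diynedione is built from a lactone whose two ends are chemically distinct, and the cycloadduct is aromatised oxidatively without base.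

Key step: step 7

Assumption: the C2 configuration is erased in step 8, so the (S) series is used only because lactone 1 is a cheap single enantiomer; the carbinol centre made in step 4 forms as a mixture and is erased in step 5. Lactone atoms map onto the target as C2(=O) → C4, C3 → C3, C4 → C2, C5 → C1.

Step 1
Reactants: 1 (S)-4-hydroxydihydrofuran-2(3H)-one [(S)-3-hydroxy-γ-butyrolactone]
Product: 2 (S)-4-methoxydihydrofuran-2(3H)-one
Conditions: MeI (5 equiv), Ag2O (1.5 equiv), CaSO4, MeCN, rt, dark
Reagents that add atoms: iodomethane, CI
Why: Purdie methylation (silver-oxide-assisted Williamson O-alkylation) needs no soluble base, so the β-oxygenated lactone should not eliminate to the butenolide, and no bond to the stereocentre is touched, which therefore stays (S).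

Step 2
Reactants: 2 (S)-4-methoxydihydrofuran-2(3H)-one
Product: 3 (S)-4-hydroxy-N,3-dimethoxy-N-methylbutanamide
Conditions: MeNH(OMe)·HCl (3 equiv), AlMe3 (3 equiv), CH2Cl2, 0 °C → rt; aqueous potassium sodium tartrate (KNaC4H4O6) work-up
Reagents that add atoms: N,O-dimethylhydroxylamine hydrochloride, CNOC.Cl
Why: Weinreb aminolysis of a lactone by the aluminium amide is Lewis-acid driven and only weakly basic, so the ring should open without loss of methoxide and leave the chain ends unambiguously different (primary alcohol at future C1, Weinreb amide at future C4).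

Step 3
Reactants: 3 (S)-4-hydroxy-N,3-dimethoxy-N-methylbutanamide
Product: 4 (S)-N,3-dimethoxy-N-methyl-4-oxobutanamide
Conditions: DMP (1.2 equiv), NaHCO3, CH2Cl2, 0 °C → rt; crude aldehyde used directly
Reagents that add atoms: none
Why: Dess–Martin oxidation of the primary alcohol under bicarbonate buffer stops at the aldehyde and avoids the amine bases that could enolise the α-methoxy aldehyde.

Step 4
Reactants: 4 (S)-N,3-dimethoxy-N-methyl-4-oxobutanamide; 5 4-ethynyl-1,2-dimethoxybenzene
Product: 8 (5S)-8-(3,4-dimethoxyphenyl)-6-hydroxy-5-methoxyocta-1,7-diyn-3-one (C6 epimer mixture), via lithium (3,4-dimethoxyphenyl)ethynide 6 (not isolated), via trimethylsilyl ether amide 7 (not isolated)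
Conditions: 5, n-BuLi (1.05 equiv each), THF, –78 °C; add 4, –78 °C; TMSCl (1.2 equiv), –78 → 0 °C; HC≡CMgBr (3 equiv), 0 °C → rt; inverse quench into cold 1 M aqueous HCl
Reagents that add atoms: ethynylmagnesium bromide, C#C[Mg]Br
Why: Chemoselective 1,2-addition of the lithium acetylide to the aldehyde (far more electrophilic than the Weinreb amide at –78 °C) is followed by in-situ silylation of the alkoxide to block lactonisation and then by Weinreb ketone synthesis with the ethynyl Grignard reagent, whose chelated tetrahedral adduct collapses only in the acidic quench that also cleaves the silyl ether and protonates the liberated amine, the new carbinol centre being formed without control because step 5 removes it.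

Step 5
Reactants: 8 (5S)-8-(3,4-dimethoxyphenyl)-6-hydroxy-5-methoxyocta-1,7-diyn-3-one
Product: 9 (S)-1-(3,4-dimethoxyphenyl)-4-methoxyocta-1,7-diyne-3,6-dione
Conditions: DMP (1.3 equiv), NaHCO3, CH2Cl2, 0 °C; filtration through a short silica pad, used at once
Reagents that add atoms: none
Why: Dess–Martin oxidation of the secondary propargylic alcohol to the ynone is base-free, so the 1,4-dione should form without the β-methoxy ketone losing methanol.

Step 6
Reactants: 10 2-chloro-1,1-dimethoxyethane (chloroacetaldehyde dimethyl acetal)
Product: 12 methoxyethyne, via sodium methoxyethynide 11 (not isolated)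
Conditions: NaNH2 (3.2 equiv), liquid NH3, –33 °C; saturated aqueous NH4Cl, –60 °C; volatile product distilled into cold ClCH2CH2Cl and kept cold
Reagents that add atoms: none
Why: Twofold base-induced elimination (methanol, then HCl) from the chloroacetal with sodium amide is the established preparation of 1-alkoxyalkynes, the alkyne being held as its sodium salt until the cold quench.

Step 7
Reactants: 9 (S)-1-(3,4-dimethoxyphenyl)-4-methoxyocta-1,7-diyne-3,6-dione; 12 methoxyethyne
Product: 13 (S)-8-(3,4-dimethoxyphenyl)-2,6-dimethoxy-2,3-dihydronaphthalene-1,4-dione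
Conditions: Cp*RuCl(cod) (10 mol %), 12 (4 equiv), ClCH2CH2Cl, 0 °C → rt, slow syringe-pump addition of 9, Ar
Reagents that add atoms: none
Why: Cp*RuCl(cod), a neutral complex of divalent ruthenium, loses cyclooctadiene and binds both ynone alkynes of 9, whose oxidative cyclisation forms C4a–C8a and gives a ruthenacycle in which six-membered ring A (C1–C2–C3–C4–C4a–C8a) is already closed; insertion of methoxyethyne then forms C5–C6 and reductive elimination forms C7–C8, closing ring B and releasing the catalyst. The closest known reaction type is the Cp*RuCl-catalysed [2+2+2] cyclotrimerisation of tethered diynes, including 1,2-bis(propioloyl)arenes, with terminal alkynes to benzo-fused diketones and quinones. Ring A closes by tether-directed intramolecular oxidative coupling of the 1,7-diyne, and ring B by intermolecular alkyne insertion followed by carbon–carbon reductive elimination, a formal [4+2] between the metallacyclic diene and the alkyne. No stereocentre is formed, and the C2 centre lies away from the reacting atoms and is not touched. The step needs cross- rather than homo-trimerisation and the C6 (meta to aryl) placement of the new methoxy group: the first should be secured by pairing the electron-poor diynone with an excess of the electron-rich ynol ether under slow addition of 9, the second by the steric difference between the unsubstituted terminus C5 and the aryl-bearing terminus C8 under the bulky Cp* ligand, which should put the methoxy-bearing alkyne carbon next to C5. The neutral medium also keeps the β-methoxy ketone from losing methanol.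

Step 8
Reactants: 13 (S)-8-(3,4-dimethoxyphenyl)-2,6-dimethoxy-2,3-dihydronaphthalene-1,4-dione
Product: 15 8-(3,4-dimethoxyphenyl)-2,6-dimethoxynaphthalene-1,4-dione (CNP0128574.0), via hydroquinone 14 (not isolated)
Conditions: TsOH·H2O (10 mol %), DDQ (1.2 equiv), 1,4-dioxane, rt
Reagents that add atoms: none
Why: Acid-catalysed keto–enol tautomerisation to the aromatic hydroquinone followed by DDQ dehydrogenation is a standard oxidative aromatisation of 2,3-dihydro-1,4-naphthoquinones, and working without base avoids the C3 carbanion that would expel the C2 methoxy group by E1cB elimination.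

Compound list
1 | (S)-4-hydroxydihydrofuran-2(3H)-one | O[C@@H]1COC(=O)C1 | starting material
2 | (S)-4-methoxydihydrofuran-2(3H)-one | CO[C@@H]1COC(=O)C1 | intermediate
3 | (S)-4-hydroxy-N,3-dimethoxy-N-methylbutanamide | CO[C@H](CO)CC(=O)N(C)OC | intermediate
4 | (S)-N,3-dimethoxy-N-methyl-4-oxobutanamide | CO[C@H](C=O)CC(=O)N(C)OC | intermediate
5 | 4-ethynyl-1,2-dimethoxybenzene | C#Cc1ccc(OC)c(OC)c1 | starting material
6 | lithium (3,4-dimethoxyphenyl)ethynide | [Li]C#Cc1ccc(OC)c(OC)c1 | intermediate
7 | (3S)-6-(3,4-dimethoxyphenyl)-N,3-dimethoxy-N-methyl-4-(trimethylsilyloxy)hex-5-ynamide (C4 epimer mixture) | CO[C@H](C(O[Si](C)(C)C)C#Cc1ccc(OC)c(OC)c1)CC(=O)N(C)OC | intermediate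
8 | (5S)-8-(3,4-dimethoxyphenyl)-6-hydroxy-5-methoxyocta-1,7-diyn-3-one (C6 epimer mixture) | CO[C@H](C(O)C#Cc1ccc(OC)c(OC)c1)CC(=O)C#C | intermediate
9 | (S)-1-(3,4-dimethoxyphenyl)-4-methoxyocta-1,7-diyne-3,6-dione | C#CC(=O)C[C@H](OC)C(=O)C#Cc1ccc(OC)c(OC)c1 | intermediate
10 | 2-chloro-1,1-dimethoxyethane | COC(CCl)OC | starting material
11 | sodium methoxyethynide | [Na]C#COC | intermediate
12 | methoxyethyne | COC#C | intermediate
13 | (S)-8-(3,4-dimethoxyphenyl)-2,6-dimethoxy-2,3-dihydronaphthalene-1,4-dione | CO[C@H]1CC(=O)c2cc(OC)cc(-c3ccc(OC)c(OC)c3)c2C1=O | intermediate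
14 | 8-(3,4-dimethoxyphenyl)-2,6-dimethoxynaphthalene-1,4-diol | COc1cc(O)c2cc(OC)cc(-c3ccc(OC)c(OC)c3)c2c1O | intermediate
15 | 8-(3,4-dimethoxyphenyl)-2,6-dimethoxynaphthalene-1,4-dione | COC1=CC(=O)c2cc(OC)cc(-c3ccc(OC)c(OC)c3)c2C1=O | target

Total step count: 8. Longest linear sequence: 7 (steps 1–5, 7, 8); step 6 is a one-step side branch.

Steps most likely to fail

Step 7. The polarised ynol ether may insert with the opposite orientation, placing the methoxy group next to the aryl-bearing carbon. It may also oligomerise at the metal before it is captured, or the diynedione may homo-trimerise. Fallback: starting from 9, the same ruthenium-catalysed cyclotrimerisation is run with commercial 2-ethynyl-4,4,5,5-tetramethyl-1,3,2-dioxaborolane. Its bulky, electronically unbiased boryl group should follow steric control and give (S)-8-(3,4-dimethoxyphenyl)-2-methoxy-6-(4,4,5,5-tetramethyl-1,3,2-dioxaborolan-2-yl)-2,3-dihydronaphthalene-1,4-dione F1. Oxidation of the C–B bond with Oxone (2KHSO5·KHSO4·K2SO4) in aqueous acetone at 0 °C should give (S)-8-(3,4-dimethoxyphenyl)-6-hydroxy-2-methoxy-2,3-dihydronaphthalene-1,4-dione F2. Purdie methylation of F2 (MeI, Ag2O) comes back to the route at 13.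

Step 8. β-Elimination of methanol across C2–C3 may compete with enolisation and strip the C2 methoxy group, and the electron-rich aryl ring may be over-oxidised. Fallback: starting from 13, double soft enolisation with TMSOTf/Et3N (CH2Cl2, –78 → 0 °C) silylates each carbonyl oxygen before its α-proton is removed, so no free enolate is present. This should give 8-(3,4-dimethoxyphenyl)-2,6-dimethoxy-1,4-bis(trimethylsilyloxy)naphthalene F3. Oxidative desilylation of F3 with (NH4)2Ce(NO3)6 in aqueous MeCN at 0 °C comes back to the route at 15.

Step 4. The alkoxide may lactonise onto the Weinreb amide before it is silylated, after which the Grignard reagent would add twice. Liberated N,O-dimethylhydroxylamine may add to the terminal ynone during the quench, and acid may cyclodehydrate the γ-hydroxy ketone. Fallback: starting from 4, the sequence is run stepwise through an isolable silyl ether. Acetylide 6 is added and the alkoxide capped with TESCl/imidazole to give (3S)-6-(3,4-dimethoxyphenyl)-N,3-dimethoxy-N-methyl-4-(triethylsilyloxy)hex-5-ynamide F4, which is purified. F4 with HC≡CMgBr (THF, 0 °C, cold acidic quench) should give (5S)-8-(3,4-dimethoxyphenyl)-5-methoxy-6-(triethylsilyloxy)octa-1,7-diyn-3-one F5. Brief treatment of F5 with dilute aqueous HCl in THF at 0 °C removes the silyl group and comes back to the route at 8.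

Further compounds
F1 | step 7 | (S)-8-(3,4-dimethoxyphenyl)-2-methoxy-6-(4,4,5,5-tetramethyl-1,3,2-dioxaborolan-2-yl)-2,3-dihydronaphthalene-1,4-dione | CO[C@H]1CC(=O)c2cc(B3OC(C)(C)C(C)(C)O3)cc(-c3ccc(OC)c(OC)c3)c2C1=O
F2 | step 7 | (S)-8-(3,4-dimethoxyphenyl)-6-hydroxy-2-methoxy-2,3-dihydronaphthalene-1,4-dione | CO[C@H]1CC(=O)c2cc(O)cc(-c3ccc(OC)c(OC)c3)c2C1=O
F3 | step 8 | 8-(3,4-dimethoxyphenyl)-2,6-dimethoxy-1,4-bis(trimethylsilyloxy)naphthalene | COc1cc(O[Si](C)(C)C)c2cc(OC)cc(-c3ccc(OC)c(OC)c3)c2c1O[Si](C)(C)C
F4 | step 4 | (3S)-6-(3,4-dimethoxyphenyl)-N,3-dimethoxy-N-methyl-4-(triethylsilyloxy)hex-5-ynamide (C4 epimer mixture) | CO[C@H](C(O[Si](CC)(CC)CC)C#Cc1ccc(OC)c(OC)c1)CC(=O)N(C)OC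
F5 | step 4 | (5S)-8-(3,4-dimethoxyphenyl)-5-methoxy-6-(triethylsilyloxy)octa-1,7-diyn-3-one (C6 epimer mixture) | CO[C@H](C(O[Si](CC)(CC)CC)C#Cc1ccc(OC)c(OC)c1)CC(=O)C#C
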